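(All runs are calculated on assumed constants, noise included.)

The time asked of the flask is 8.0 h, and before fitting anything I ask how far J can get in that time.

in all of them: L 0.192 M

| flask | G | D | E | remark | time |
|---|---|---|---|---|---|
| ash | 0.34 M | 0.34 M | 2.4 mM | run made earlier |  |
| elm | 0.53 M | 0.53 M | 2.4 mM | run made earlier |  |
| alder | 0.24 M | 0.24 M | 4.8 mM | run made earlier |  |
| flask | 0.24 M | 0.24 M | 2.4 mM |  | 8.0 h |

- ash (time / h: J / %, Z / %): 0.500: 2.5, 0; 1.50: 11.4, 0; 3.00: 20.8, 1.0; 5.00: 27.0, 2.2; 6.00: 26.4, 1.6
- elm (time / h: J / %, Z / %): 1.33: 7.9, 0; 2.50: 14.2, 2.4; 4.00: 16.2, 0; 5.00: 18.8, 1.1; 6.00: 16.1, 0.6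
- alder (time / h: J / %, Z / %): 0.500: 5.2, 1.8; 1.00: 10.1, 0; 2.00: 24.8, 0.7; 3.00: 31.2, 0.3; 6.00: 38.2, 0.8

(standard deviation of a reading: 1 percentage point)

* excess of J over Z in the product at 10 min
* excess of J over Z in the product at 8.0 h
* part of the G and D charged together that has reacted at 8.0 h

- E is single-handed; G and D are mirror images of each other, charged as a racemate, each of them at the stated concentration
- solid, in amounts per volume of the solution: L
- the numbers in the tables scatter by 1 percentage point (one standard deviation)
- at the start none of L is in solution
- an excess is the difference of the two amounts in percent of their sum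
- an excess is below zero if the other one leads

In the flask, the charge of L in percent of the G and D together charged is 40.0%. I call this the L ceiling, taking L as the limiting reagent. The same sum gives 28.2% for ash and 18.1% for elm, and at 5.00 h J reads 27.0% and 18.8%, so charge and readings tell the same story.

A second way uses the clock. The flask is the alder recipe with half the E, so if the rate goes with E, its 8.0 h counts as 4.00 h in alder. Alder's J plus Z reads 31.5% at 3.00 h and 39.0% at 6.00 h. My own figure for the reacted part is read on the straight line between these two readings at 4.00 h: 34.0%, which is lower than the ceiling. Where the two ways part, the ceiling is the one that cheats as a forecast, since it carries no time. I keep it as the upper bound on the reacted part, so long as L is the limiting reagent.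

The forecast reads the plateaus likewise, “J levels off near 0.192 M in every run”. It gives an excess of J over Z of 93% (84% to 98%) at 10 min and 90% (80% to 95%) at 8.0 h, and a reacted part of 36.5% (32% to 40%) at 8.0 h, which is higher than my figure.

The flask gives an excess of 97.3% at 10 min and 97.0% at 8.0 h, and a reacted part of 37.3% at 8.0 h, so the later excess stands above the forecast.

    Q + E + G → E + J (k = 1900 M⁻² h⁻¹)
    Q + E + D → E + Z (k = 26.0 M⁻² h⁻¹)
    G ⇌ D (k = 0.910 h⁻¹)
    L ⇌ Q, rate k4*(cs4 - [Q]) while solid is left; crystals form when [Q] > cs4 (solubility = 0.130 M, k = 0.970 h⁻¹)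
    Q ⇌ X (K = 0.650, k = 0.350 h⁻¹)

At 8.00 h in the flask, solid L stands at 0% of its charge, while Q and X, which forms from Q, stand at 0.00531 M and 0.00744 M. Together they come to 2.66% of the G and D charged, and this with 37.3% makes 40.0% against the ceiling of 40.0%. With 0.12 M of L and the other charges as in the flask, the ceiling is 25.0%. That neighbour flask has J at 23.6% at 8.00 h, and its reacted part is 23.9%.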